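## Structural features

The target (C26H32O5) is a bibenzyl: a hexasubstituted benzoic acid ring A joined through a saturated CH2–CH2 tether to a para-hydroxyphenyl ring B. Every position of ring A is occupied: C1 carries the carboxyl group, C2 a methoxy group, C3 a prenyl group, C4 a free hydroxyl, C5 a second prenyl group and C6 the arylethyl tether. There is no stereocentre and no stereogenic double bond, so the problem is one of regiochemistry and of telling three phenolic oxygens apart (C2 methylated, C4 and ring B free). The fragile parts are the two trisubstituted prenyl alkenes flanking the C4 hydroxyl, which would cyclise to chromans under acid and would not survive hydrogenation or electrophilic oxidants. The electron-rich, doubly ortho-substituted benzoic acid is also delicate: it is prone to decarboxylation in hot acid and its esters resist hydrolysis. The real difficulty is to place six different substituents on one ring without late electrophilic prenylation or carboxylation, and to unmask acid and phenols under neutral conditions. The key step uses the local symmetry of C3–C4–C5: two identical prenyl-bearing carbons flank the oxygenated C4, which is the α-carbon/carbonyl/α'-carbon array of a symmetric ketone. The complementary C6–C1–C2 segment has C6 at the ketone level and C2 at the carboxylic level with the carboxyl on C1, the pattern of an acylmalonate, so joining the two three-carbon pieces gives ring A directly in the aromatic oxidation state.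

## Logic of the disconnections

17 to 16. The three O–allyl bonds (carboxyl oxygen at C1, ether oxygen at C4, ether oxygen of ring B) are cut together. This comes last because the free acid and the prenyl-flanked C4 phenol tolerate neither acid nor hydrogenolysis, and a doubly ortho-substituted benzoate cannot be saponified mildly. One neutral allyl-transfer step replaces three deprotections. The forward step must ionise two aryl allyl ethers, one of them crowded, without touching the prenyl alkenes.

16 to 15. The O–CH3 bond at C2 is cut. The C2 hydroxyl is hydrogen-bonded to the ester carbonyl and is the least reactive oxygen, so it is alkylated when it is the only free hydroxyl and regiochemistry needs no control. The forward step must be forcing enough for a chelated, flanked phenol yet spare the ester.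

15 to 14. The O–allyl bond at C4 is cut. This returns to the resorcylate with both hydroxyls free and relies on the one dependable difference between them: the C4 hydroxyl is para to the ester, more acidic and not chelated. The forward step must stop at monoalkylation.

14 to 12 plus 7 (through 13). Ring A is cut at C5–C6 and at C2–C3. Cutting there turns a hexasubstituted arene into two acyclic, achiral three-carbon pieces that already carry all six substituents. The symmetry of 12 removes any regiochemical question in the first bond formation, and the oxidation levels of 7 make the ring aromatic without an oxidant. The geminal allyl esters of 7 guarantee an ester cis to the incoming chain and leave behind an ester that can later be removed without hydrolysis. The forward step must form a C–C bond at a fully substituted β-carbon, must close through carbon and not oxygen, and must use bases that respect allyl esters and the allyl ether.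

7 to 6. The C6–Cl bond is traced back to the enol C–O bond of an acylmalonate. The chloride is the leaving group that lets C6 enter at the ketone level. The forward deoxychlorination must keep the double bond in conjugation with the two esters.

6 to 3 plus 4 (through 5). The C1–C6 bond is cut, which is a C-acylation of a malonate by an activated arylpropanoic acid. The gain is two simple building blocks. The demand is clean mono-C-acylation.

3 to 1 (through 2). The ring-B O–allyl bond is cut. The phenol must be capped before the acid is activated, and allyl is chosen so that it leaves in the final step with the other allyl groups.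

12 to 11, then 11 to 8 plus 9 (through 10). In 12 the two C–H bonds at the α-carbons are traced back to C–CO2CH3 bonds of 11. In 11 the two bonds between those carbons and the prenyl CH2 groups are cut, one after the other through 10. The ester groups make each α-carbon acidic enough for mild alkylation and direct the second prenyl group to the other side of the ketone. The forward sequence needs 2,4- and not 2,2-dialkylation, two equivalents of 9 and a neutral decarboxylation.

## Other disconnections considered

Alternative 1: The cut is at the two CH2–CH= bonds inside the prenyl groups on C3 and C5. In the forward direction the bis(benzylic chloride) methyl 3,5-bis(chloromethyl)-4-(ethoxycarbonyloxy)-2-methoxy-6-[2-(4-triisopropylsilyloxyphenyl)ethyl]benzoate A1 would be coupled twice with 1-bromo-2-methylprop-1-ene A2. The coupling is electroreductive, at a cathode with a zinc anode, NiBr2(dme) and a 4,4'-dialkyl-2,2'-bipyridine ligand, and would give methyl 4-(ethoxycarbonyloxy)-2-methoxy-3,5-bis(3-methylbut-2-enyl)-6-[2-(4-triisopropylsilyloxyphenyl)ethyl]benzoate A3.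
- In its favour: the prenyl positions are fixed by the chloromethyl groups, so on regiochemical certainty it is the equal of the chosen plan. The reductive, base-free radical/organonickel mechanism is gentler than enolate chemistry, and on this point it is the better plan. It is also more modular for analogues.
- Against it: no ring is formed, so the hexasubstituted core of A1 still has to be made, with chloromethylation distinguishing ring A from ring B. Benzylic chlorides ortho to an acylated phenol are exposed to quinone methide formation, homocoupling and hydrodechlorination, and both couplings must succeed on one molecule. The end game needs hydrolysis of a doubly ortho-substituted methyl benzoate next to an aryl methyl ether, plus carbonate and silyl removal.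
- Step economy: core synthesis, twofold coupling and three unmaskings should exceed the nine steps of the chosen plan.

Alternative 2: The cut is at C2–C3 and C4–C5 (Danheiser benzannulation). Heating 2-(3-methylbut-2-enyl)-3-[2-(4-triisopropylsilyloxyphenyl)ethyl]cyclobut-2-en-1-one A4 with triisopropyl[(5-methylhex-4-en-1-ynyl)oxy]silane A5 would open the cyclobutenone to a vinylketene. This adds to the siloxyalkyne, and 4π opening, 6π closure and tautomerisation would give 2,4-bis(3-methylbut-2-enyl)-3-triisopropylsilyloxy-5-[2-(4-triisopropylsilyloxyphenyl)ethyl]phenol A6.
- In its favour: the pericyclic cascade is regiospecific and needs no reagent. It also delivers the two ring-A oxygens already differentiated (free hydroxyl at C2, silyl ether at C4). On that point it is better than the chosen plan, which spends step 7 on this distinction. Like the chosen plan it needs no oxidant.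
- Against it: A6 has hydrogen at C1. The carboxyl would have to be introduced afterwards at the most crowded position, by halogenation–metalation or Kolbe–Schmitt chemistry, in the presence of two prenyl alkenes and electron-rich ring B. Both A4 and A5 are multistep, sensitive compounds.
- Step economy: clearly longer, with the late carboxylation as the weak point.

Alternative 3: The cut is at C1–C6 (biomimetic aldol folding). A masked triketo acid, taken here as the dimethyl ketal 6-[6-(4-allyloxyphenyl)-4,4-dimethoxy-1,3-bis(3-methylbut-2-enyl)-2-oxohexyl]-2,2-dimethyl-4H-1,3-dioxin-4-one A7, would be unmasked with dilute acid. Triethylamine would then drive the dioxinone α-carbon onto the C6 ketone, and dehydration and enolisation would give 7-hydroxy-2,2-dimethyl-6,8-bis(3-methylbut-2-enyl)-5-[2-(4-allyloxyphenyl)ethyl]-4H-1,3-benzodioxin-4-one A8.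
- In its favour: only one C–C bond is made on a chain that already fixes the substitution pattern, and the base is mild. The carboxyl and the C2 oxygen arrive tied together, so the two ring-A oxygens are distinguished from the start. On that point it equals or betters the chosen plan.
- Against it: A7 is a 1,3,5-tricarbonyl equivalent with two prenylated α-carbons. Its assembly needs several acylations and C-prenylations with C/O selectivity problems. The acid step endangers the prenyl alkenes and invites γ-pyranone formation, and the aldol must reach a hindered ketone. From A8 the dioxinone still has to be opened, C4 protected, C2 methylated and the ester cleaved, so the end game is no shorter than in the chosen plan.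
- Step economy: longer linear sequence than the chosen plan.

Key step: step 6

Assumption: the target is achiral, so no configuration has to be set; the stereocentres of 10, 11 and 13 are transient and are carried as mixtures. The key step balances as C13H22O (12) + C21H23ClO5 (7) = C31H38O5 (14) + HCl + C3H6O.

## Route

Step 1
Reactants: 1 3-(4-hydroxyphenyl)propanoic acid
Product: 3 3-(4-allyloxyphenyl)propanoic acid, via allyl 3-(4-allyloxyphenyl)propanoate 2 (not isolated)
Conditions: allyl bromide (2.4 equiv), K2CO3 (3 equiv), DMF, 50 °C; then 2 M NaOH, MeOH, 50 °C, same flask; 1 M HCl to pH 2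
Reagents that add atoms: allyl bromide, C=CCBr
Why: Williamson O-allylation of the phenoxide (the carboxylate is allylated too), then saponification of the unhindered allyl ester in the same flask; the aryl allyl ether is inert to hydroxide.

Step 2
Reactants: 3 3-(4-allyloxyphenyl)propanoic acid; 4 diallyl malonate
Product: 6 diallyl 2-[3-(4-allyloxyphenyl)propanoyl]malonate, via 3-(4-allyloxyphenyl)propanoyl chloride 5 (not isolated)
Conditions: (COCl)2 (1.2 equiv), DMF (cat.), CH2Cl2, 0 °C → rt, evaporate; then 4 (1.1 equiv), MgCl2 (1.1 equiv), Et3N (2.2 equiv), MeCN, 0 °C → rt; 1 M HCl
Reagents that add atoms: none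
Why: Acid chloride formation, then C-acylation of the malonate enolate generated by MgCl2/Et3N soft enolisation; the product is held as its magnesium chelate, which should prevent diacylation and O-acylation.

Step 3
Reactants: 6 diallyl 2-[3-(4-allyloxyphenyl)propanoyl]malonate
Product: 7 diallyl 2-[1-chloro-3-(4-allyloxyphenyl)propylidene]malonate
Conditions: POCl3 (4 equiv), Bu3N (1.1 equiv), toluene, 85 °C; pour on ice
Reagents that add atoms: phosphoryl chloride, O=P(Cl)(Cl)Cl
Why: Deoxychlorination of a β-dicarbonyl enol: the enol oxygen is phosphorylated and chloride displaces dichlorophosphate by addition–elimination, the established access to 1-chloroalkylidene malonates; the two esters are identical, so no alkene geometry arises.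

Step 4
Reactants: 8 dimethyl 3-oxopentanedioate; 9 prenyl bromide (1-bromo-3-methylbut-2-ene)
Product: 11 dimethyl 2,4-bis(3-methylbut-2-enyl)-3-oxopentanedioate (mixture of diastereomers), via dimethyl 2-(3-methylbut-2-enyl)-3-oxopentanedioate 10 (not isolated)
Conditions: NaH (1.05 equiv), THF, 0 °C, then 9 (1.05 equiv), rt; then NaH (1.05 equiv), 0 °C, and a second portion of 9 (1.05 equiv), rt, same flask; aq. NH4Cl
Reagents that add atoms: prenyl bromide (9, second equivalent), CC(C)=CCBr
Why: Two successive enolate C-alkylations in one flask: the first equivalent of 9 gives the mono-prenyl keto diester 10, whose unsubstituted C4 methylene is the more acidic and less hindered site, so the second equivalent of 9 should enter at C4 and not at C2; SN2 attack at the primary allylic carbon keeps each prenyl group linear.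

Step 5
Reactants: 11 dimethyl 2,4-bis(3-methylbut-2-enyl)-3-oxopentanedioate
Product: 12 2,10-dimethylundeca-2,9-dien-6-one
Conditions: LiCl (4 equiv), H2O (4 equiv), DMSO, 150 °C
Reagents that add atoms: none
Why: Krapcho dealkoxycarbonylation: chloride demethylates each β-keto ester and the carboxylate loses CO2 through the ketone enol; the neutral medium spares the prenyl alkenes and avoids the retro-Claisen cleavage that hydroxide can cause in 3-oxoglutarates.

Step 6
Reactants: 12 2,10-dimethylundeca-2,9-dien-6-one; 7 diallyl 2-[1-chloro-3-(4-allyloxyphenyl)propylidene]malonate
Product: 14 allyl 2,4-dihydroxy-3,5-bis(3-methylbut-2-enyl)-6-[2-(4-allyloxyphenyl)ethyl]benzoate, via keto alkylidenemalonate adduct 13 (not isolated)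
Conditions: 12 (2.1 equiv), LiN(SiMe3)2 (2.1 equiv), THF, −78 °C; 7 (1.0 equiv), −78 → −20 °C; then KOtBu (2.5 equiv), allyl alcohol (6 equiv), THF, 0 → 40 °C; aq. NH4Cl
Reagents that add atoms: none
Why: Michael addition–elimination followed by an intramolecular Claisen (Dieckmann-type) acylation, overall a [3+3] benzannulation. The lithium enolate of 12 adds to the chlorine-bearing β-carbon of 7 and the malonate enolate so formed expels chloride, making the C5–C6 bond and giving 13; LiN(SiMe3)2 is chosen so that no nucleophilic amine is present to displace the vinylic chloride. Adduct 13 is more acidic than 12 (its C5–H is α to the ketone and vinylogous to both esters), so the second equivalent of enolate serves as its base and the excess 12 is recovered. Potassium allyloxide (from KOtBu and allyl alcohol) then equilibrates the anions, and the minor α'-enolate at C3 attacks the ester cis to the keto chain in a 6-(enolendo)-exo-trig closure that forms C2–C3 and ring A; loss of allyloxide and two enolisations should give the aromatic phenoxide of 14. The closest known reaction type is the Michael–Claisen condensation of ketone enolates with alkoxymethylene- or alkylidene-malonates. No stereocentre is created, since the C5 centre of 13 is racemic and is erased on aromatisation. The step needs carbon over oxygen acylation and a single regiochemistry: the geminal diester always offers a cis ester, the symmetry of 12 makes the first enolisation unambiguous, the matched and nucleophilic allyloxide can reopen any 2-pyranone formed through oxygen without scrambling the ester, and the aromatic phenoxide is the thermodynamic sink. Because C2 arrives at the acid level and C6 at the ketone level, no oxidant meets the prenyl groups.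

Step 7
Reactants: 14 allyl 2,4-dihydroxy-3,5-bis(3-methylbut-2-enyl)-6-[2-(4-allyloxyphenyl)ethyl]benzoate
Product: 15 allyl 4-allyloxy-2-hydroxy-3,5-bis(3-methylbut-2-enyl)-6-[2-(4-allyloxyphenyl)ethyl]benzoate
Conditions: allyl bromide (1.1 equiv), K2CO3 (1.5 equiv), acetone, rt → 40 °C
Reagents that add atoms: allyl bromide, C=CCBr
Why: Williamson etherification under mild carbonate conditions: only the C4 hydroxyl (para to the ester, more acidic, not hydrogen-bonded) should be ionised and alkylated, while the C2 hydroxyl stays in its chelate with the ester carbonyl; both ortho positions of the new ether are blocked, so no Claisen rearrangement can follow.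

Step 8
Reactants: 15 allyl 4-allyloxy-2-hydroxy-3,5-bis(3-methylbut-2-enyl)-6-[2-(4-allyloxyphenyl)ethyl]benzoate
Product: 16 allyl 4-allyloxy-2-methoxy-3,5-bis(3-methylbut-2-enyl)-6-[2-(4-allyloxyphenyl)ethyl]benzoate
Conditions: MeI (5 equiv), Cs2CO3 (2 equiv), DMF, 40 °C
Reagents that add atoms: iodomethane, CI
Why: O-Methylation of the last, chelated phenol through its well-dissociated caesium phenoxide in DMF with excess MeI; no other nucleophilic site remains, so regiochemistry is not in question.

Step 9
Reactants: 16 allyl 4-allyloxy-2-methoxy-3,5-bis(3-methylbut-2-enyl)-6-[2-(4-allyloxyphenyl)ethyl]benzoate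
Product: 17 4-hydroxy-6-[2-(4-hydroxyphenyl)ethyl]-2-methoxy-3,5-bis(3-methylbut-2-enyl)benzoic acid
Conditions: Pd(PPh3)4 (10 mol %), morpholine (12 equiv), THF, degassed, rt → 35 °C; pH 4 citrate buffer
Reagents that add atoms: none
Why: Tsuji–Trost-type deallylation: zerovalent palladium ionises the allyl ester and both aryl allyl ethers to π-allyl complexes that morpholine intercepts; the C-prenyl groups carry no leaving group and stay inert, and the neutral conditions avoid chroman formation and decarboxylation.

## Compound list

1 | 3-(4-hydroxyphenyl)propanoic acid | OC(=O)CCc1ccc(O)cc1 | starting material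
2 | allyl 3-(4-allyloxyphenyl)propanoate (not isolated) | C=CCOC(=O)CCc1ccc(OCC=C)cc1 | intermediate
3 | 3-(4-allyloxyphenyl)propanoic acid | OC(=O)CCc1ccc(OCC=C)cc1 | intermediate
4 | diallyl malonate | C=CCOC(=O)CC(=O)OCC=C | starting material
5 | 3-(4-allyloxyphenyl)propanoyl chloride (not isolated) | ClC(=O)CCc1ccc(OCC=C)cc1 | intermediate
6 | diallyl 2-[3-(4-allyloxyphenyl)propanoyl]malonate | C=CCOC(=O)C(C(=O)OCC=C)C(=O)CCc1ccc(OCC=C)cc1 | intermediate
7 | diallyl 2-[1-chloro-3-(4-allyloxyphenyl)propylidene]malonate | C=CCOC(=O)C(C(=O)OCC=C)=C(Cl)CCc1ccc(OCC=C)cc1 | intermediate
8 | dimethyl 3-oxopentanedioate | COC(=O)CC(=O)CC(=O)OC | starting material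
9 | prenyl bromide (1-bromo-3-methylbut-2-ene) | CC(C)=CCBr | starting material
10 | dimethyl 2-(3-methylbut-2-enyl)-3-oxopentanedioate (racemic, not isolated) | COC(=O)C(CC=C(C)C)C(=O)CC(=O)OC | intermediate
11 | dimethyl 2,4-bis(3-methylbut-2-enyl)-3-oxopentanedioate (mixture of diastereomers) | COC(=O)C(CC=C(C)C)C(=O)C(CC=C(C)C)C(=O)OC | intermediate
12 | 2,10-dimethylundeca-2,9-dien-6-one | CC(C)=CCCC(=O)CCC=C(C)C | intermediate
13 | diallyl 2-[1-[2-(4-allyloxyphenyl)ethyl]-7-methyl-2-(3-methylbut-2-enyl)-3-oxooct-6-enylidene]malonate (racemic, not isolated) | C=CCOC(=O)C(C(=O)OCC=C)=C(CCc1ccc(OCC=C)cc1)C(CC=C(C)C)C(=O)CCC=C(C)C | intermediate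
14 | allyl 2,4-dihydroxy-3,5-bis(3-methylbut-2-enyl)-6-[2-(4-allyloxyphenyl)ethyl]benzoate | C=CCOC(=O)c1c(O)c(CC=C(C)C)c(O)c(CC=C(C)C)c1CCc1ccc(OCC=C)cc1 | intermediate
15 | allyl 4-allyloxy-2-hydroxy-3,5-bis(3-methylbut-2-enyl)-6-[2-(4-allyloxyphenyl)ethyl]benzoate | C=CCOC(=O)c1c(O)c(CC=C(C)C)c(OCC=C)c(CC=C(C)C)c1CCc1ccc(OCC=C)cc1 | intermediate
16 | allyl 4-allyloxy-2-methoxy-3,5-bis(3-methylbut-2-enyl)-6-[2-(4-allyloxyphenyl)ethyl]benzoate | C=CCOC(=O)c1c(OC)c(CC=C(C)C)c(OCC=C)c(CC=C(C)C)c1CCc1ccc(OCC=C)cc1 | intermediate
17 | 4-hydroxy-6-[2-(4-hydroxyphenyl)ethyl]-2-methoxy-3,5-bis(3-methylbut-2-enyl)benzoic acid | COc1c(CC=C(C)C)c(O)c(CC=C(C)C)c(CCc2ccc(O)cc2)c1C(=O)O | target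

## Step count and risk

Total step count: 9. Longest linear sequence: 7 steps (steps 1, 2, 3, 6, 7, 8, 9, from 1); the ketone branch (steps 4 and 5) joins at step 6.

Step 6 (key step). What may go wrong: proton transfer from the γ-methylene of 7 to the α-branched enolate may outrun conjugate addition at the fully substituted β-carbon. The hindered carbon acylation may also lose to closure through the enolate oxygen, so that material stalls before aromatisation. Fallback: setting out from 7, the same two-stage annulation is run with the unhindered lithium enolate of acetone (LiN(SiMe3)2, THF, −78 °C; then KOtBu/allyl alcohol). This should give allyl 2,4-dihydroxy-6-[2-(4-allyloxyphenyl)ethyl]benzoate F1. The two prenyl groups are then placed on C3 and C5 by twofold C-alkylation of the sodium phenoxide of F1 with 9 (NaH, toluene, rt → 60 °C, a non-polar medium that favours carbon over oxygen alkylation). This returns to the route at 14.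

Step 3. What may go wrong: at the temperature needed for deoxychlorination the new double bond may migrate out of conjugation, HCl may be lost to give an allenyl malonate, or the allyl β-keto ester may undergo a Carroll-type [3,3] rearrangement. Fallback: setting out from 6, O-methylation of the enol with (trimethylsilyl)diazomethane (toluene–MeOH, 0 °C → rt) should give diallyl 2-[3-(4-allyloxyphenyl)-1-methoxypropylidene]malonate F2. Its methoxy group serves as the leaving group in the same addition–elimination with the lithium enolate of 12 (THF, −78 → 0 °C). The adduct is isolated after an NH4Cl quench, so that methanol is removed before any ester exchange. This returns to the route at 13, which is closed to 14 with KOtBu/allyl alcohol as in step 6.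

Step 4. What may go wrong: the second alkylation may occur at the already substituted carbon of 10 (2,2-dialkylation), and O-alkylation or SN2' attack may give isomeric material that is hard to separate. Fallback: setting out from 9, acetone N,N-dimethylhydrazone is deprotonated (LiN(iPr)2, THF, −78 → 0 °C) and alkylated with 9 to give 1,1-dimethyl-2-(6-methylhept-5-en-2-ylidene)hydrazine F3. A second deprotonation, which should take place at the remaining methyl group, and alkylation with 9 give 2-(2,10-dimethylundeca-2,9-dien-6-ylidene)-1,1-dimethylhydrazine F4. Hydrolysis in a two-phase mixture of aqueous oxalic acid and diethyl ether returns to the route at 12.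

Step 7. What may go wrong: discrimination between the two hydroxyls may be lost, through alkylation of the chelated C2 hydroxyl or sluggish reaction at the doubly flanked C4 hydroxyl. Fallback: setting out from 14, Mitsunobu etherification with allyl alcohol (PPh3, diisopropyl azodicarboxylate, THF, 0 °C → rt) engages only the more acidic, non-hydrogen-bonded phenol as the pronucleophile. This returns to the route at 15 without any new compound.

## Further compounds

F1 | step 6 | allyl 2,4-dihydroxy-6-[2-(4-allyloxyphenyl)ethyl]benzoate | C=CCOC(=O)c1c(O)cc(O)cc1CCc1ccc(OCC=C)cc1
F2 | step 3 | diallyl 2-[3-(4-allyloxyphenyl)-1-methoxypropylidene]malonate | C=CCOC(=O)C(C(=O)OCC=C)=C(OC)CCc1ccc(OCC=C)cc1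
F3 | step 4 | 1,1-dimethyl-2-(6-methylhept-5-en-2-ylidene)hydrazine | CC(C)=CCCC(C)=NN(C)C
F4 | step 4 | 2-(2,10-dimethylundeca-2,9-dien-6-ylidene)-1,1-dimethylhydrazine | CC(C)=CCCC(CCC=C(C)C)=NN(C)C
F0 | step 7 | none | none
A1 | alternative 1 | methyl 3,5-bis(chloromethyl)-4-(ethoxycarbonyloxy)-2-methoxy-6-[2-(4-triisopropylsilyloxyphenyl)ethyl]benzoate | COC(=O)c1c(OC)c(CCl)c(OC(=O)OCC)c(CCl)c1CCc1ccc(O[Si](C(C)C)(C(C)C)C(C)C)cc1
A2 | alternative 1 | 1-bromo-2-methylprop-1-ene | CC(C)=CBr
A3 | alternative 1 | methyl 4-(ethoxycarbonyloxy)-2-methoxy-3,5-bis(3-methylbut-2-enyl)-6-[2-(4-triisopropylsilyloxyphenyl)ethyl]benzoate | COC(=O)c1c(OC)c(CC=C(C)C)c(OC(=O)OCC)c(CC=C(C)C)c1CCc1ccc(O[Si](C(C)C)(C(C)C)C(C)C)cc1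
A4 | alternative 2 | 2-(3-methylbut-2-enyl)-3-[2-(4-triisopropylsilyloxyphenyl)ethyl]cyclobut-2-en-1-one | O=C1CC(CCc2ccc(O[Si](C(C)C)(C(C)C)C(C)C)cc2)=C1CC=C(C)C
A5 | alternative 2 | triisopropyl[(5-methylhex-4-en-1-ynyl)oxy]silane | CC(C)=CCC#CO[Si](C(C)C)(C(C)C)C(C)C
A6 | alternative 2 | 2,4-bis(3-methylbut-2-enyl)-3-triisopropylsilyloxy-5-[2-(4-triisopropylsilyloxyphenyl)ethyl]phenol | Oc1cc(CCc2ccc(O[Si](C(C)C)(C(C)C)C(C)C)cc2)c(CC=C(C)C)c(O[Si](C(C)C)(C(C)C)C(C)C)c1CC=C(C)C
A7 | alternative 3 | 6-[6-(4-allyloxyphenyl)-4,4-dimethoxy-1,3-bis(3-methylbut-2-enyl)-2-oxohexyl]-2,2-dimethyl-4H-1,3-dioxin-4-one (mixture of diastereomers) | CC1(C)OC(=O)C=C(O1)C(CC=C(C)C)C(=O)C(CC=C(C)C)C(OC)(OC)CCc1ccc(OCC=C)cc1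
A8 | alternative 3 | 7-hydroxy-2,2-dimethyl-6,8-bis(3-methylbut-2-enyl)-5-[2-(4-allyloxyphenyl)ethyl]-4H-1,3-benzodioxin-4-one | CC1(C)OC(=O)c2c(CCc3ccc(OCC=C)cc3)c(CC=C(C)C)c(O)c(CC=C(C)C)c2O1
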